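## Retrosynthetic overview

1. Last step: the target comes from a 9β-activated 9,11-seco-spongian trans-decalin. C5 shifts from C10 to C9 (ring B 6→5, ring A 6→7) and a C20 proton is lost, as in the proposed biogenesis of the rearranged spongians.
2. The γ-lactone comes from the C11 acid and the C16 hydroxyl (seco-acid lactonisation). C12, C13 and the C13–C14 bond come from a tandem conjugate addition/hydroxylation of a decalin-fused lactone enolate on a menthyloxybutenolide.
3. The C8 quaternary centre comes from reductive alkylation of 8α-acetoxy-11-nordriman-9-one with methyl bromoacetate. The 9-ketone then gives the 9β-oxygen, used first as lactone tether and finally as leaving group.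
4. Rings A/B are taken from (−)-sclareol (a biosynthetically cyclised labdane), degraded to the 11-nor-9-ketone.
5. Ring order: decalin A/B (purchased) → temporary C15–O9 γ-lactone → C11–O16 γ-lactone → 6/6 to 5/7 reorganisation.

Numbering: labdane/spongian numbers are used throughout. The decalin is C1–C10 with the gem-dimethyl on C4 and methyls on C8 and C10 (C20). In the side chain, C14 is on C8, C15 is the CH2O on C14, and C13–C16H2–O–C11(=O)–C12 is the γ-lactone. α/β refer to the usual terpenoid orientation (C10 methyl = β).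

Assumption: the (+)-menthol-derived (5S)-5-menthyloxyfuran-2(5H)-one used in step 6 is bought as such (otherwise it takes two steps from furfural and (+)-menthol).

## Route

Step 1
Reactants: 1 (−)-sclareol
Product: 4 8α-acetoxy-13,14,15,16-tetranorlabdan-12-oic acid, via hydroxy ketone 2 (not isolated), via sclareol oxide 3 (not isolated)
Conditions: RuCl3·xH2O (2 mol %), NaIO4 (excess), EtOAc/MeCN/H2O, 25–40 °C
Reagents that add atoms: sodium periodate, [Na+].[O-]I(=O)(=O)=O (oxygen, relayed by RuO4); water, O
Why: RuO4 oxidative degradation (RuCl3/NaIO4) cleaves the vinyl carbinol to the methyl ketone, which cyclodehydrates to the enol ether sclareol oxide and is cleaved at C12=C13 to the acetoxy acid, leaving the C5, C8, C9 and C10 stereocentres of sclareol untouched.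

Step 2
Reactants: 4 8α-acetoxy-13,14,15,16-tetranorlabdan-12-oic acid
Product: 5 drim-9(11)-en-8α-yl acetate
Conditions: Pb(OAc)4, Cu(OAc)2 (cat.), pyridine, PhH, 80 °C
Reagents that add atoms: none
Why: Kochi oxidative decarboxylation gives the primary C11 radical, which divalent copper oxidises with loss of the only β-hydrogen (H9) to the exocyclic 9(11)-alkene, so no stereocentre is formed and C8 is untouched.

Step 3
Reactants: 5 drim-9(11)-en-8α-yl acetate
Product: 7 8α-acetoxy-11-nordriman-9-one, via ozonide 6 (not isolated)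
Conditions: O3, CH2Cl2, −78 °C; then Me2S, −78 °C → rt
Reagents that add atoms: ozone, [O-][O+]=O
Why: Ozonolysis (Criegee) of the 1,1-disubstituted alkene with reductive work-up removes C11 as formaldehyde and leaves the C9 ketone between the quaternary C10 and the acetoxy-bearing C8.

Step 4
Reactants: 7 8α-acetoxy-11-nordriman-9-one; 8 methyl bromoacetate
Product: 10 methyl 2-(9-oxo-11-nordriman-8α-yl)acetate, via lithium enolate 9 (not isolated)
Conditions: Li (2.1 equiv), NH3/THF, −78 °C; NH3 evaporated; then 8, THF/DMPU, −78 → 0 °C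
Reagents that add atoms: none
Why: Stork-type reductive alkylation, in which two-electron reduction of the α-acetoxy ketone expels acetate to give the only possible (C8=C9) enolate, which is C-alkylated on the α face anti to the axial C10 methyl (1,3-diaxial avoidance), making C8 quaternary with CH2CO2Me α and CH3 β.

Step 5
Reactants: 10 methyl 2-(9-oxo-11-nordriman-8α-yl)acetate
Product: 12 2-(9β-hydroxy-11-nordriman-8α-yl)acetic acid 15→9 lactone (trans-fused γ-lactone), via hydroxy ester 11 (not isolated)
Conditions: NaBH4, MeOH/THF, 0 °C → rt; then p-toluenesulfonic acid (cat.), PhMe, 60 °C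
Reagents that add atoms: none
Why: Borohydride reduction of the neopentylic C9 ketone along the axial trajectory on the α face, away from both β-axial methyls, gives the equatorial 9β-alcohol, which lactonises with the equatorial C8 acetate arm to a trans-fused γ-lactone of the sclareolide type.

Step 6
Reactants: 12 2-(9β-hydroxy-11-nordriman-8α-yl)acetic acid 15→9 lactone; 13 (5S)-5-[(1S,2R,5S)-menthyloxy]furan-2(5H)-one
Product: 16 C14-(12-hydroxy-16-menthyloxy-γ-lactonyl) lactone (12S,13S,14R,16S), via lactone enolate 14 (not isolated), via butanolide enolate 15 (not isolated)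
Conditions: LiN(iPr)2, THF, −78 °C; 13, −78 °C; then 3-phenyl-2-(phenylsulfonyl)oxaziridine, −78 °C; AcOH
Reagents that add atoms: 3-phenyl-2-(phenylsulfonyl)oxaziridine (Davis oxaziridine), O=S(=O)(N1OC1c1ccccc1)c1ccccc1
Why: Feringa tandem conjugate addition–enolate trapping, in which the lactone enolate reacts on its α face (anti to the C8 and C10 methyls) with the butenolide anti to the menthyloxy group and the resulting enolate is hydroxylated anti to the new C13 substituent, setting C14, C13 and C12 in one flask.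

Step 7
Reactants: 16 C14-(12-hydroxy-16-menthyloxy-γ-lactonyl) lactone
Product: 20 9β,12,15-triol γ-lactone (C11 carbonyl and O on C16; 12S,13R,14R), via aldehyde carboxylate 17 (not isolated), via hydroxy carboxylate 18 (not isolated), via tetraol carboxylate 19 (not isolated)
Conditions: LiOH (1.1 equiv), NaBH4, THF/H2O, 0 °C; solvent exchange, LiBH4, THF/MeOH, 0 → 45 °C; then 2 M HCl, rt
Reagents that add atoms: lithium hydroxide, [Li+].[OH-] (one C11 carboxyl oxygen)
Why: Feringa-type unmasking followed by chemoselective reduction, in which hydroxide opens only the activated acyloxy-acetal lactone (menthol leaves and NaBH4 reduces the C16 aldehyde before C13 can epimerise), the C11 carboxylate is inert to LiBH4 while the hindered C15 lactone is reduced to the 9,15-diol, and acid closes the five-membered lactone from the C16 hydroxyl as in the biogenetic seco-acid.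

Step 8
Reactants: 20 9β,12,15-triol γ-lactone
Product: 21 12,15-di-O-acetyl-9β-ol γ-lactone (12S,13R,14R)
Conditions: Ac2O, pyridine, 4-(dimethylamino)pyridine (cat.), CH2Cl2, 0 °C → rt
Reagents that add atoms: acetic anhydride, CC(=O)OC(C)=O
Why: Acylation is selective for the primary C15 and secondary C12 hydroxyls because the 9β-hydroxyl lies between two quaternary carbons and is gauche to both axial methyls, and no stereocentre is touched.

Step 9
Reactants: 21 12,15-di-O-acetyl-9β-ol γ-lactone
Product: 23 target CNP0234964.1, via 9β-triflate 22 (not isolated)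
Conditions: Tf2O, 2,6-di-tert-butyl-4-methylpyridine, CH2Cl2, −78 → 0 °C
Reagents that add atoms: none
Why: Wagner–Meerwein ring contraction–expansion of the kind known from solvolytic decalin-to-hydroazulene rearrangements and ring A contraction of 3β-hydroxy triterpenoids, in which the equatorial 9β-triflate is antiperiplanar to the C5–C10 bond so that C5 migrates to C9 with inversion at C9 and retention at C5 (cis-fused 5/7 system with H5, H9 and the C8 side chain on one face), and the hindered pyridine removes a C20 proton from the C10 cation to give the exocyclic alkene.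

## Compound list

1 | (−)-sclareol, (13R)-labd-14-ene-8α,13-diol | CC1(C)CCC[C@@]2(C)[C@H]1CC[C@@](C)(O)[C@@H]2CC[C@@](C)(O)C=C | starting material
2 | 8α-hydroxy-14,15-dinorlabdan-13-one | CC1(C)CCC[C@@]2(C)[C@H]1CC[C@@](C)(O)[C@@H]2CCC(C)=O | intermediate
3 | sclareol oxide, 8α,13-epoxy-14,15-dinorlabd-12-ene | CC1(C)CCC[C@@]2(C)[C@H]1CC[C@@]1(C)OC(C)=CC[C@H]21 | intermediate
4 | 8α-acetoxy-13,14,15,16-tetranorlabdan-12-oic acid | CC1(C)CCC[C@@]2(C)[C@H]1CC[C@@](C)(OC(C)=O)[C@@H]2CC(=O)O | intermediate
5 | drim-9(11)-en-8α-yl acetate (exocyclic C9=CH2, 8β-CH3) | CC1(C)CCC[C@@]2(C)[C@H]1CC[C@@](C)(OC(C)=O)C2=C | intermediate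
6 | ozonide of 5 (spiro-1,2,4-trioxolane at C9) | CC1(C)CCC[C@@]2(C)[C@H]1CC[C@@](C)(OC(C)=O)C23OCOO3 | intermediate
7 | 8α-acetoxy-11-nordriman-9-one | CC1(C)CCC[C@@]2(C)[C@H]1CC[C@@](C)(OC(C)=O)C2=O | intermediate
8 | methyl bromoacetate | COC(=O)CBr | starting material
9 | lithium C8=C9 enolate of 11-nordriman-9-one | [Li+].CC1(C)CCC[C@@]2(C)[C@H]1CCC(C)=C2[O-] | intermediate
10 | methyl 2-(9-oxo-11-nordriman-8α-yl)acetate (C8: CH2CO2Me α, CH3 β) | CC1(C)CCC[C@@]2(C)[C@H]1CC[C@@](C)(CC(=O)OC)C2=O | intermediate
11 | methyl 2-(9β-hydroxy-11-nordriman-8α-yl)acetate | CC1(C)CCC[C@@]2(C)[C@H]1CC[C@@](C)(CC(=O)OC)[C@@H]2O | intermediate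
12 | 2-(9β-hydroxy-11-nordriman-8α-yl)acetic acid 15→9 lactone (trans-fused γ-lactone) | CC1(C)CCC[C@@]2(C)[C@H]1CC[C@@]1(C)CC(=O)O[C@H]21 | intermediate
13 | (5S)-5-[(1S,2R,5S)-menthyloxy]furan-2(5H)-one | O=C1C=C[C@@H](O[C@H]2C[C@@H](C)CC[C@@H]2C(C)C)O1 | starting material
14 | lithium enolate (C14=C15) of 12 | [Li+].CC1(C)CCC[C@@]2(C)[C@H]1CC[C@@]1(C)C=C([O-])O[C@H]21 | intermediate
15 | lithium enolate (C11=C12) of the conjugate adduct of 14 and 13 (C13–C14 bond formed; C13 substituent trans to O-menthyl) | [Li+].CC1(C)CCC[C@@]2(C)[C@H]1CC[C@@]1(C)[C@@H]([C@@H]3[C@@H](O[C@H]4C[C@@H](C)CC[C@@H]4C(C)C)OC([O-])=C3)C(=O)O[C@H]21 | intermediate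
16 | lactone 12 carrying at C14 (α, trans to the C8 methyl) a 12-hydroxy-16-menthyloxy-γ-lactone bonded through C13; 12-OH and 16-O-menthyl both trans to the C13–C14 bond (12S,13S,14R,16S) | CC1(C)CCC[C@@]2(C)[C@H]1CC[C@@]1(C)[C@@H]([C@@H]3[C@@H](O[C@H]4C[C@@H](C)CC[C@@H]4C(C)C)OC(=O)[C@H]3O)C(=O)O[C@H]21 | intermediate
17 | lithium C11 carboxylate with C16 aldehyde and 12-OH (menthol lost; C15–O9 lactone intact) | [Li+].CC1(C)CCC[C@@]2(C)[C@H]1CC[C@@]1(C)[C@@H]([C@H](C=O)[C@H](O)C(=O)[O-])C(=O)O[C@H]21 | intermediate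
18 | lithium C11 carboxylate with 12-OH and 16-OH (C15–O9 lactone intact) | [Li+].CC1(C)CCC[C@@]2(C)[C@H]1CC[C@@]1(C)[C@@H]([C@H](CO)[C@H](O)C(=O)[O-])C(=O)O[C@H]21 | intermediate
19 | lithium 9β,12,15,16-tetrahydroxy C11 carboxylate | [Li+].CC1(C)CCC[C@@]2(C)[C@H]1CC[C@@](C)([C@H](CO)[C@H](CO)[C@H](O)C(=O)[O-])[C@@H]2O | intermediate
20 | 11-nordriman-9β-ol with C8 (α) bearing C14H(CH2OH) bonded to C13 of a 12-hydroxy γ-lactone (C11 carbonyl, O on C16; 12-OH trans to C14; 12S,13R,14R) | CC1(C)CCC[C@@]2(C)[C@H]1CC[C@@](C)([C@H](CO)[C@@H]3COC(=O)[C@H]3O)[C@@H]2O | intermediate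
21 | 12,15-di-O-acetate of 20 (free 9β-OH) | CC1(C)CCC[C@@]2(C)[C@H]1CC[C@@](C)([C@H](COC(C)=O)[C@@H]3COC(=O)[C@H]3OC(C)=O)[C@@H]2O | intermediate
22 | 9β-triflate of 21 | CC1(C)CCC[C@@]2(C)[C@H]1CC[C@@](C)([C@H](COC(C)=O)[C@@H]3COC(=O)[C@H]3OC(C)=O)[C@@H]2OS(=O)(=O)C(F)(F)F | intermediate
23 | CNP0234964.1: cis-fused perhydroazulene (H5, H9 and the C8 side chain on one face; C8 methyl on the other; exocyclic C10=CH2; gem-dimethyl on C4) with C8 bearing C14H(CH2OAc) bonded to C13 of the 12-acetoxy γ-lactone (12S,13R,14R) | C=C1CCCC(C)(C)[C@@H]2CC[C@@](C)([C@H](COC(C)=O)[C@@H]3COC(=O)[C@H]3OC(C)=O)[C@H]12 | target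

## Step count and risks

Total: 9 steps. Longest linear sequence: 9 steps (1 → 23); 8 and 13 are purchased.

**Step 9 (most likely to fail).** The C10 cation can lose a proton from C1 (or C9) instead of C20, and migration of C7 (from C8) competes with that of C5. The electron-poor side chain on C8 and the better migrating tertiary C5 argue for the wanted shift, but the exo/endo ratio is open.
Fallback: it sets out from 21 and returns at 23. Activation of 21 with Tf2O and plain pyridine at 25 °C lets the cation settle by Zaitsev proton loss from C1 to the ring A trisubstituted 1(10)-ene isomer F1. This is then moved to the exocyclic position by photochemical contra-thermodynamic positional isomerisation: allylic hydrogen abstraction by photoexcited (Bu4N)4W10O32, radical capture by the cobaloxime Co(dmgH)2(py)Cl and hydrogen redelivery at the ring carbon, in MeCN at 390 nm.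

**Step 6.** The hindered lactone enolate may add sluggishly to the butenolide or deprotonate it, and the in-flask hydroxylation may be incomplete.
Fallback: it sets out from 12 and returns at 16. Lactone 12 is converted (LiN(iPr)2, TBSCl) into the tert-butyldimethylsilyl ketene acetal F2. A Mukaiyama–Michael addition of F2 to 13 under TBSOTf catalysis at −78 °C gives the silyl ketene acetal of the adduct F3, with the same facial preferences. Rubottom oxidation of F3 with dimethyldioxirane gives the 12-silyloxy lactone F4, and HF·pyridine then frees the 12-hydroxyl to give 16.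

**Step 7.** Hydroxide may open the hindered lactone too, which would then escape reduction. The final acid closure could also give some δ-lactone through the C15 hydroxyl.
Fallback: it sets out from 16 and returns at 20. Only the LiOH/NaBH4 stage is run (through 17 and 18) and acidification gives the isolable bis-lactone F5. The unhindered α-hydroxy γ-lactone of F5 is opened selectively with pyrrolidine to the hydroxy amide F6. LiBH4 then reduces the hindered C15 lactone, leaving the amide, to give the tetraol amide F7. Warm aqueous acid lactonises the γ-hydroxy amide, expelling pyrrolidine, to give 20.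

## Further compounds

F1 | step 9 | 1(10)-ene isomer of 23 (ring A trisubstituted alkene, CH3 on C10) | CC1=CCCC(C)(C)[C@@H]2CC[C@@](C)([C@H](COC(C)=O)[C@@H]3COC(=O)[C@H]3OC(C)=O)[C@H]12
F2 | step 6 | tert-butyldimethylsilyl ketene acetal (C14=C15) of 12 | CC1(C)CCC[C@@]2(C)[C@H]1CC[C@@]1(C)C=C(O[Si](C)(C)C(C)(C)C)O[C@H]21
F3 | step 6 | tert-butyldimethylsilyl ketene acetal (C11=C12) of the conjugate adduct of F2 and 13 | CC1(C)CCC[C@@]2(C)[C@H]1CC[C@@]1(C)[C@@H]([C@@H]3[C@@H](O[C@H]4C[C@@H](C)CC[C@@H]4C(C)C)OC(O[Si](C)(C)C(C)(C)C)=C3)C(=O)O[C@H]21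
F4 | step 6 | 12-O-tert-butyldimethylsilyl ether of 16 | CC1(C)CCC[C@@]2(C)[C@H]1CC[C@@]1(C)[C@@H]([C@@H]3[C@@H](O[C@H]4C[C@@H](C)CC[C@@H]4C(C)C)OC(=O)[C@H]3O[Si](C)(C)C(C)(C)C)C(=O)O[C@H]21
F5 | step 7 | bis-lactone: lactone 12 carrying at C14 (α) the 12-hydroxy γ-lactone (C16 = CH2) | CC1(C)CCC[C@@]2(C)[C@H]1CC[C@@]1(C)[C@@H]([C@@H]3COC(=O)[C@H]3O)C(=O)O[C@H]21
F6 | step 7 | C11 pyrrolidine amide with 12-OH and 16-OH (C15–O9 lactone intact) | CC1(C)CCC[C@@]2(C)[C@H]1CC[C@@]1(C)[C@@H]([C@H](CO)[C@H](O)C(=O)N3CCCC3)C(=O)O[C@H]21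
F7 | step 7 | C11 pyrrolidine amide 9β,12,15,16-tetraol | CC1(C)CCC[C@@]2(C)[C@H]1CC[C@@](C)([C@H](CO)[C@H](CO)[C@H](O)C(=O)N3CCCC3)[C@@H]2O
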